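**Plan**
- Retrosynthetic cuts: first the three O–MOM bonds. Then a C2–C4 bond is re-drawn inside ring C (O1–C2–C3–C4–C4a–C8a). This turns the pyranone into the five-membered ring O1–C2–C4–C4a–C8a of a cyclopropa[b]benzofuran, with C3 as the cyclopropane CH2.
- Enabling feature: the C4 carbonyl stands 1,3 to C2, and C2 carries both O1 and ring B. Ring C is therefore the opened, C-protonated (homoenolate) form of a cyclopropanol whose benzylic C2–C4 bond is the one predisposed to break.
- Further cuts: the three aryl–prenyl bonds (ArBr + prenylzinc, made while the ketone is masked and C2 is locked as a quaternary cyclopropane carbon). Then the two bonds to C3 (flat 2-aryl-3-silyloxybenzofuran + CH2), then O1–C2 (O–H insertion of a diazoketone), then C4–C4a (Friedel–Crafts acylation).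
- Forward order: rings A and B are bought; furan ring (step 5); cyclopropane by dearomatisation (step 6); prenyl groups (step 7); strain-release enlargement 5→6 to ring C (step 8); deprotection (step 9).
- Stereochemistry: a chiral zinc carbenoid selects one face of the flat benzofuran in step 6. The cis-fused (1aR,6bR)-cyclopropane passes its C1a configuration to C2 by rear-side protonation (inversion) in step 8, giving (2S).

Key step: step 8

Assumption: the inversion course of step 8 is taken from the closest analogies. If it turns out opposite, switching the dipeptide enantiomer in step 6 supplies the required antipode of 9 with no other change.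
Numbering: flavanone numbering is used for 12 and 13. Cyclopropa[b]benzofuran numbering is used for 9–11 (C1 = CH2, C1a = carbon on O2 carrying ring B, C6b = carbinol carbon).

**Step 1**
Reactants: 1 phloroglucinol; 2 3-bromo-4-hydroxyphenylacetic acid
Product: 3 deoxybenzoin 2-(3-bromo-4-hydroxyphenyl)-1-(2,4,6-trihydroxyphenyl)ethan-1-one
Conditions: BF3·OEt2 (solvent), 85 °C; aq NaOAc work-up
Reagents that add atoms: none
Why: Friedel–Crafts C-acylation of the very electron-rich, threefold-symmetric phenol by the BF3-activated arylacetic acid should stop at the chelated, deactivated mono-ketone, which is the standard entry to 2,4,6-trihydroxydeoxybenzoins.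

**Step 2**
Reactants: 3 deoxybenzoin
Product: 4 tribromide 1-(3,5-dibromo-2,4,6-trihydroxyphenyl)-2-(3-bromo-4-hydroxyphenyl)ethan-1-one
Conditions: NBS (2.0 equiv), MeCN, −20 → 0 °C
Reagents that add atoms: N-bromosuccinimide, O=C1CCC(=O)N1Br
Why: Electrophilic aromatic bromination; the two free positions of the acylphloroglucinol ring are far more nucleophilic than the ortho-bromophenol ring B or the ketone enol, so two equivalents should mark exactly the carbons that later carry the ring A prenyl groups.

**Step 3**
Reactants: 4 tribromide
Product: 5 tri-MOM ether 1-[3,5-dibromo-2-hydroxy-4,6-bis(methoxymethoxy)phenyl]-2-[3-bromo-4-(methoxymethoxy)phenyl]ethan-1-one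
Conditions: MOMCl (3.2 equiv), i-Pr2NEt, CH2Cl2, 0 °C → rt
Reagents that add atoms: chloromethyl methyl ether (MOMCl), COCCl
Why: Phenol O-alkylation; one of the two equivalent ortho-hydroxyls should stay free because it is chelated to the ketone and flanked by bromine, which is the usual selectivity of acylphloroglucinols.

**Step 4**
Reactants: 5 tri-MOM ether
Product: 6 diazoketone 2-diazo-1-[3,5-dibromo-2-hydroxy-4,6-bis(methoxymethoxy)phenyl]-2-[3-bromo-4-(methoxymethoxy)phenyl]ethan-1-one
Conditions: p-ABSA (1.2 equiv), DBU (2.5 equiv), MeCN, 0 °C → rt; used without delay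
Reagents that add atoms: 4-acetamidobenzenesulfonyl azide (p-ABSA), CC(=O)Nc1ccc(cc1)S(=O)(=O)N=[N+]=[N-]
Why: Regitz diazo transfer onto the doubly activated (benzylic and α-keto) CH2; ring A has no free position, so azo coupling of the phenoxide cannot intervene.

**Step 5**
Reactants: 6 diazoketone
Product: 8 silyloxybenzofuran 5,7-dibromo-2-[3-bromo-4-(methoxymethoxy)phenyl]-4,6-bis(methoxymethoxy)-3-(trimethylsilyloxy)benzofuran, via coumaranone 7 (not isolated)
Conditions: Rh2(OAc)4 (1 mol %), CH2Cl2, rt, Ar; then Et3N, TMSCl, 0 °C; filtration through Et3N-deactivated silica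
Reagents that add atoms: chlorotrimethylsilane, C[Si](C)(C)Cl
Why: Intramolecular O–H insertion of the rhodium carbenoid closes the five-membered ring (proton transfer makes it irreversible, unlike ylide formation at the flanking OMOM), and the acidic, autoxidation-prone C2–H ketone 7 is O-silylated at once with gain of benzofuran aromaticity, so its labile stereocentre is erased on purpose.

**Step 6**
Reactants: 8 silyloxybenzofuran
Product: 9 tribromo-cyclopropane (1aR,6bR)-3,5-dibromo-1a-[3-bromo-4-(methoxymethoxy)phenyl]-4,6-bis(methoxymethoxy)-6b-(trimethylsilyloxy)-1a,6b-dihydro-1H-cyclopropa[b]benzofuran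
Conditions: Et2Zn, CH2I2, N-Boc-Val-Pro-OMe (1.25 equiv; D,D or L,L, whichever handedness delivers (1aR,6bR)-9), CH2Cl2, −40 → 0 °C; pyridine quench; Et3N-deactivated silica
Reagents that add atoms: diiodomethane, ICI
Why: Proposed new method: concerted butterfly-type methylene transfer from a dipeptide-bound iodomethylzinc species to the C2=C3 bond of 8, which is an ene-diol diether (O1 and OSiMe3 on the two alkene carbons) in the weakly aromatic furan half and the only nucleophilic π bond present at this stage (hence bromides in place of prenyl groups); the closest known reaction type is the dipeptide-mediated asymmetric Simmons–Smith cyclopropanation of aryl-substituted silyl enol ethers, which has not been shown on a tetrasubstituted heteroaromatic enol ether; the ring fusion can only be cis, so the face chosen by the chiral carbenoid sets C1a and C6b together, and the pyridine quench removes ZnI2 before it can isomerise the donor-rich cyclopropane.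

**Step 7**
Reactants: 9 tribromo-cyclopropane
Product: 10 triprenyl-cyclopropane (1aR,6bR)-4,6-bis(methoxymethoxy)-1a-[4-(methoxymethoxy)-3-(3-methylbut-2-enyl)phenyl]-3,5-bis(3-methylbut-2-enyl)-6b-(trimethylsilyloxy)-1a,6b-dihydro-1H-cyclopropa[b]benzofuran
Conditions: prenylZnBr·LiCl (4.5 equiv), Pd(OAc)2 (5 mol %), CPhos (10 mol %), THF, rt → 45 °C
Reagents that add atoms: prenylzinc bromide, CC(C)=CC[Zn]Br (prepared from prenyl bromide, CC(C)=CCBr, and zinc dust/LiCl in THF)
Why: Threefold Negishi coupling with a bulky biaryl dialkylphosphine ligand, a system known to deliver linear (α) prenyl arenes; the allylzinc finds no carbonyl to add to because the ketone is masked, and both stereocentres are quaternary and untouched.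

**Step 8**
Reactants: 10 triprenyl-cyclopropane
Product: 12 protected flavanone (2S)-5,7-bis(methoxymethoxy)-2-[4-(methoxymethoxy)-3-(3-methylbut-2-enyl)phenyl]-6,8-bis(3-methylbut-2-enyl)chroman-4-one, via cyclopropanol 11 (not isolated)
Conditions: K2CO3 (0.2 equiv), MeOH–THF (4:1), −20 → 0 °C; AcOH quench at −20 °C
Reagents that add atoms: none
Why: Proposed new method: methoxide removes the silyl group, and the alkoxide of 11 pushes its electron pair into the carbonyl forming at C6b, which breaks the zero bridge C1a–C6b shared by the three- and five-membered rings, so the cyclopropane CH2 becomes C3 and the ring O2–C1a–C6b–C6a–C2a becomes the six-membered pyranone, driven by release of the 2-oxabicyclo[3.1.0]hexane strain and by aryl ketone conjugation. The closest known reaction types are the alkaline methanolysis of 1-silyloxybicyclo[n.1.0]alkanes to ketones and the base-induced homoenolate opening of 2-arylcyclopropanols, which cleaves the bond to the benzylic carbon and protonates it from the rear (SE2, inversion) in protic media; neither has been used on an oxa-bicyclic 1,2-dioxygenated cyclopropane to make a chromanone. No ring is closed by a new bond: the six-membered ring arises by bond cleavage alone (one-carbon 5→6 enlargement), so no closure mode has to be satisfied. The only new stereocentre, C2–H, is controlled by C1a of 10: methanol delivers the proton to the back lobe of the breaking C1a–C6b bond, so (1aR) should become (2S), while C6b disappears as the carbonyl. The step needs endocyclic rather than exocyclic (C1–C6b) cleavage, which is secured by ring B and O2 on C1a (benzylic, inductively stabilised carbanion character against a primary one) and by the MOM ether that keeps ring B from becoming an electron-releasing phenoxide. It also needs the product to survive, so the base is catalytic, the temperature low and the quench acidic, which should keep the E1cB opening to the chalcone (the racemisation path) slower than the opening of the strained alkoxide.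

**Step 9**
Reactants: 12 protected flavanone
Product: 13 target (2S)-5,7-dihydroxy-2-[4-hydroxy-3-(3-methylbut-2-enyl)phenyl]-6,8-bis(3-methylbut-2-enyl)chroman-4-one
Conditions: 3 M aq HCl, MeOH, 45 °C, short reaction time; work-up kept below pH 7
Reagents that add atoms: none
Why: Acid-catalysed acetal exchange of the three MOM ethers, the customary last step for prenylated flavanones; C2 is configurationally stable in acid (racemisation needs base-induced retro-oxa-Michael opening), and mild temperature and short time should outrun chroman formation between prenyl groups and neighbouring phenols.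

**Compound list**
1 | phloroglucinol (benzene-1,3,5-triol) | Oc1cc(O)cc(O)c1 | starting material
2 | 3-bromo-4-hydroxyphenylacetic acid | OC(=O)Cc1ccc(O)c(Br)c1 | starting material
3 | 2-(3-bromo-4-hydroxyphenyl)-1-(2,4,6-trihydroxyphenyl)ethan-1-one | O=C(Cc1ccc(O)c(Br)c1)c1c(O)cc(O)cc1O | intermediate
4 | 1-(3,5-dibromo-2,4,6-trihydroxyphenyl)-2-(3-bromo-4-hydroxyphenyl)ethan-1-one | O=C(Cc1ccc(O)c(Br)c1)c1c(O)c(Br)c(O)c(Br)c1O | intermediate
5 | 1-[3,5-dibromo-2-hydroxy-4,6-bis(methoxymethoxy)phenyl]-2-[3-bromo-4-(methoxymethoxy)phenyl]ethan-1-one | O=C(Cc1ccc(OCOC)c(Br)c1)c1c(O)c(Br)c(OCOC)c(Br)c1OCOC | intermediate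
6 | 2-diazo derivative of 5 (α-aryl-α-diazoketone) | O=C(C(=[N+]=[N-])c1ccc(OCOC)c(Br)c1)c1c(O)c(Br)c(OCOC)c(Br)c1OCOC | intermediate
7 | 5,7-dibromo-2-[3-bromo-4-(methoxymethoxy)phenyl]-4,6-bis(methoxymethoxy)benzofuran-3(2H)-one (racemic, labile C2–H, not isolated) | O=C1C(c2ccc(OCOC)c(Br)c2)Oc2c(Br)c(OCOC)c(Br)c(OCOC)c12 | intermediate
8 | 5,7-dibromo-2-[3-bromo-4-(methoxymethoxy)phenyl]-4,6-bis(methoxymethoxy)-3-(trimethylsilyloxy)benzofuran | C[Si](C)(C)Oc1c(-c2ccc(OCOC)c(Br)c2)oc2c(Br)c(OCOC)c(Br)c(OCOC)c12 | intermediate
9 | (1aR,6bR)-tribromo-silyloxycyclopropa[b]benzofuran | COCOc1ccc(cc1Br)[C@]23C[C@@]2(O[Si](C)(C)C)c4c(OCOC)c(Br)c(OCOC)c(Br)c4O3 | intermediate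
10 | (1aR,6bR)-triprenyl-silyloxycyclopropa[b]benzofuran | COCOc1ccc(cc1CC=C(C)C)[C@]23C[C@@]2(O[Si](C)(C)C)c4c(OCOC)c(CC=C(C)C)c(OCOC)c(CC=C(C)C)c4O3 | intermediate
11 | (1aR,6bR)-triprenyl-cyclopropa[b]benzofuran-6b-ol (reacts as its alkoxide, not isolated) | COCOc1ccc(cc1CC=C(C)C)[C@]23C[C@@]2(O)c4c(OCOC)c(CC=C(C)C)c(OCOC)c(CC=C(C)C)c4O3 | intermediate
12 | (2S)-5,7,4'-tris-O-MOM-6,8,3'-triprenylflavanone | COCOc1ccc(cc1CC=C(C)C)[C@@H]2CC(=O)c3c(OCOC)c(CC=C(C)C)c(OCOC)c(CC=C(C)C)c3O2 | intermediate
13 | (2S)-5,7,4'-trihydroxy-6,8,3'-triprenylflavanone (CID158519) | CC(C)=CCc1cc([C@@H]2CC(=O)c3c(O)c(CC=C(C)C)c(O)c(CC=C(C)C)c3O2)ccc1O | target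

**Total step count:** 9. **Longest linear sequence:** 9 steps (1 or 2 → 13).

**Steps most likely to fail**

1. Step 6. The tetrasubstituted, still partly aromatic π bond may resist methylene transfer, the chiral carbenoid may discriminate poorly between the two faces, or zinc salts may isomerise the donor-rich cyclopropane.
   - The fallback keeps a 5→6 enlargement but runs it as a radical Dowd–Beckwith reaction and takes the stereochemistry from a kinetic resolution.
   - It sets out from 7, isolated under argon after the rhodium stage instead of being silylated.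
   - C-alkylation of its enolate with CH2I2 (K2CO3, DMF) would give the racemic 2-(iodomethyl)benzofuranone F1.
   - Bu3SnH/AIBN (slow addition, benzene, 80 °C) abstracts the alkyl iodide much faster than the aryl bromides. The primary radical adds to the C3 carbonyl, and the cyclopropyloxy radical opens to the benzylic α-oxy radical. Hydrogen transfer would then give the racemic tribromoflavanone F2.
   - A threefold Stille coupling with tributyl(prenyl)stannane (Pd(PPh3)4, DMF, 100 °C; neutral, so the ketone is tolerated) would give the racemic triprenylflavanone F3.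
   - Asymmetric transfer hydrogenation with a Rh–TsDPEN catalyst (HCO2H/Et3N), run as a kinetic resolution, would reduce the (2R)-ketone to the cis-flavan-4-ol F4. The (2S)-ketone remains, and the sequence rejoins the route at 12.

2. Step 8. The exocyclic cyclopropane bond may cleave instead of the endocyclic one. Configuration may also erode, either through a free, planarising benzylic carbanion or through base-induced ring opening of the product.
   - The fallback gives up chirality transfer but keeps the enlargement. It sets out from 10.
   - FeCl3 in DMF at 0 °C is the known one-electron oxidative ring enlargement of silyloxycyclopropanes, which breaks the bond toward the more stabilised radical. Followed by NaOAc/MeOH, it would give the protected triprenylflavone F5.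
   - Copper hydride-catalysed asymmetric conjugate reduction (Cu(OAc)2, chiral bisphosphine, silane), a reaction type established for 2-substituted chromones and inert toward prenyl groups, would then set C2 and return to the route at 12.

3. Step 7. Coupling may stay incomplete at the two ring A bromides, each flanked by two ortho oxygen substituents, or some prenyl may be transferred through its branched (γ) terminus.
   - The fallback separates C–C coupling from construction of the trisubstituted alkene. It sets out from 9.
   - A threefold Stille allylation with the smaller allyltributylstannane (Pd catalyst, CsF, dioxane), where linear and branched transfer give the same group, would give the triallyl cyclopropane F6.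
   - A threefold cross-metathesis with 2-methyl-2-butene (second-generation Ru–NHC catalyst, CH2Cl2, 40 °C) would convert the allyl groups into prenyl groups and return to the route at 10.

**Further compounds**
F1 | step 6 | rac-5,7-dibromo-2-[3-bromo-4-(methoxymethoxy)phenyl]-2-(iodomethyl)-4,6-bis(methoxymethoxy)benzofuran-3(2H)-one | O=C1C(CI)(c2ccc(OCOC)c(Br)c2)Oc2c(Br)c(OCOC)c(Br)c(OCOC)c12
F2 | step 6 | rac-6,8-dibromo-2-[3-bromo-4-(methoxymethoxy)phenyl]-5,7-bis(methoxymethoxy)chroman-4-one | O=C1CC(c2ccc(OCOC)c(Br)c2)Oc2c(Br)c(OCOC)c(Br)c(OCOC)c12
F3 | step 6 | rac-5,7,4'-tris-O-MOM-6,8,3'-triprenylflavanone | COCOc1ccc(cc1CC=C(C)C)C2CC(=O)c3c(OCOC)c(CC=C(C)C)c(OCOC)c(CC=C(C)C)c3O2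
F4 | step 6 | (2R,4R)-5,7,4'-tris-O-MOM-6,8,3'-triprenylflavan-4-ol | COCOc1ccc(cc1CC=C(C)C)[C@H]2C[C@@H](O)c3c(OCOC)c(CC=C(C)C)c(OCOC)c(CC=C(C)C)c3O2
F5 | step 8 | 5,7,4'-tris-O-MOM-6,8,3'-triprenylflavone | COCOc1ccc(cc1CC=C(C)C)-c2cc(=O)c3c(OCOC)c(CC=C(C)C)c(OCOC)c(CC=C(C)C)c3o2
F6 | step 7 | (1aR,6bR)-triallyl-silyloxycyclopropa[b]benzofuran | COCOc1ccc(cc1CC=C)[C@]23C[C@@]2(O[Si](C)(C)C)c4c(OCOC)c(CC=C)c(OCOC)c(CC=C)c4O3
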